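**Plan**

- Cuts: (a) the primary ester C–O between the two halves (carboxylate of the eastern acid + spiro-epoxide on the western ring); (b) west: the seven-membered lactone C(=O)–O and its enoate C=C; (c) east: the enoate C=C, then the ring C=C together with a C–CO2H bond (decarboxylative dehydration of a β-hydroxy acid); (d) both carbocycles by [4+2] between one diene, (3E)-5-methyl-1,1-bis(trimethylsilyloxy)hexa-1,3-diene, and the two enantiomers of 5-menthyloxy-2(5H)-furanone.
- Enabling feature: in the eastern cyclohexene the adjacent ring CH–iPr and CH–alkenyl are cis, and the ring C=C lies between the alkenyl-bearing CH and C(CH2OH). Restoring CO2H on the olefinic CH and OH on C(CH2OH) makes this ring the endo adduct of an E-diene and a cis-butenolide. The western cyclohexane (CH–iPr, CH–alkenyl, CH–CO2R, C(OH)CH2O) is the same adduct, not decarboxylated, with the opposite absolute configuration at the CH–iPr/CH–alkenyl pair.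
- Forward: western carbocycle (step 4) → methylenation, Wittig, seven-membered lactone (step 10) → spiro-epoxide; then eastern carbocycle by the second cycloaddition (step 12, last ring) → diol, Wittig, loss of CO2/H2O → dihydroxy acid; union by epoxide opening; ester acidolysis.
- Stereochemistry: addition anti to the menthyloxy acetal carbon fixes the absolute configuration of each half; cis-dienophile, E-diene and endo transition state give the all-cis CH array; epoxidation/osmylation anti to that array sets the tertiary carbinol; the stabilized Wittig ylide sets both E-enoates.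
- Helpers: the butenolide carbonyl (activation, regiocontrol) stays as the lactone carbonyl in the west and leaves as CO2 in the east; menthol is recovered; the silyl ketal becomes ketone, then CH2.

Key step: step 12

Assumption: (5R)-5-(l-menthyloxy)- and (5S)-5-(d-menthyloxy)-2(5H)-furanone are taken as purchased dienophiles (each is otherwise one acetalisation of 5-hydroxy-2(5H)-furanone with the respective menthol, followed by crystallisation).

**Route**

Step 1
Reactants: 1 3-methylbutanal; 2 malonic acid
Product: 3 (E)-5-methylhex-3-enoic acid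
Conditions: Et3N (1.1 equiv), neat, 90 °C
Reagents that add atoms: none
Why: Knoevenagel–Doebner condensation without pyridine (Ragoussis variant) decarboxylates through the vinylogous carboxylate and should give the (E)-alk-3-enoic acid, which places the E double bond where the diene needs it.

Step 2
Reactants: 3 (E)-5-methylhex-3-enoic acid
Product: 4 (3E)-5-methyl-1,1-bis(trimethylsilyloxy)hexa-1,3-diene
Conditions: LiN(iPr)2 (2.2 equiv), THF, −78 → 0 °C; Me3SiCl, −78 → 23 °C; filtration under argon, distillation
Reagents that add atoms: chlorotrimethylsilane C[Si](C)(C)Cl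
Why: Double deprotonation (acid, then the allylic α-CH2) and O,O-silylation is the standard entry to vinylketene bis-silyl acetals, and the E geometry of the C3=C4 bond is not touched.

Step 3
Reactants: 5 tert-butyl (triphenylphosphoranylidene)acetate (2 equiv); 6 (chloromethoxy)triisopropylsilane
Product: 7 tert-butyl 3-[(triisopropylsilyl)oxy]-2-(triphenylphosphoranylidene)propanoate
Conditions: CH2Cl2, 0 → 23 °C; filtration of the phosphonium chloride
Reagents that add atoms: none
Why: C-Alkylation of an ester-stabilized ylide by an α-chloro ether with transylidation (the second equivalent of 5 takes up HCl) should deliver the hydroxymethyl carbon already O-silylated.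

Step 4
Reactants: 4 (3E)-5-methyl-1,1-bis(trimethylsilyloxy)hexa-1,3-diene; 8 (5S)-5-(d-menthyloxy)furan-2(5H)-one
Product: 10 western enone lactone acetal [cis-fused (3S)-4-isopropyl-3-(d-menthyloxy)-3a,4-dihydroisobenzofuran-1,7(3H,7aH)-dione], via bis-silyl ketal cycloadduct 9 (not isolated)
Conditions: toluene, BHT (cat.), 80 °C; then 1 M HCl, THF, 0 °C
Reagents that add atoms: none
Why: Thermal Diels–Alder reaction of a vinylketene acetal with the alkoxybutenolide, the same event as key step 12 in the mirror-image series: addition anti to the menthyloxy group, endo, with the dioxygenated terminus bonding to the carbonyl α-carbon, should give the all-cis array, and cold acid hydrolyses the silyl ketal to the ketone.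

Step 5
Reactants: 10 western enone lactone acetal
Product: 11 western keto lactone acetal
Conditions: H2 (1 atm), 10% Pd/C, EtOAc, 23 °C
Reagents that add atoms: none
Why: Heterogeneous hydrogenation of the conjugated disubstituted C=C; no stereocenter is created and the lactone acetal is inert.

Step 6
Reactants: 11 western keto lactone acetal
Product: 12 western methylidene lactone acetal
Conditions: Zn, CH2Br2, TiCl4, THF; then 11 in CH2Cl2, 0 → 23 °C
Reagents that add atoms: dibromomethane BrCBr
Why: Lombardo–Takai methylenation uses a non-basic geminal dimetal reagent that olefinates easily enolized ketones and spares lactones, and the ring-fusion CH between the two carbonyl-type groups can only keep the cis fusion.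

Step 7
Reactants: 12 western methylidene lactone acetal
Product: 13 western pseudo-acid (hydroxy lactone, both lactol epimers)
Conditions: AcOH/H2O/THF (3:1:1), 55 °C
Reagents that add atoms: water O
Why: Acid hydrolysis of the pseudo-ester (γ-alkoxy-γ-lactone acetal) should unmask the cis formyl acid as its hydroxy lactone and return d-menthol, while the weak acid leaves the 1,1-disubstituted alkene untouched.

Step 8
Reactants: 13 western pseudo-acid; 7 tert-butyl 3-[(triisopropylsilyl)oxy]-2-(triphenylphosphoranylidene)propanoate
Product: 14 western seco acid silyl ether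
Conditions: 7 (2.5 equiv), toluene, 70 °C
Reagents that add atoms: none
Why: Wittig olefination of a lactol in equilibrium with its formyl acid by an α-substituted stabilized ylide (as with 2-formylbenzoic acid) should give the trisubstituted enoate with the ester trans to the ring carbon (E), so the oxymethyl arm is cis to the ring as the lactone requires.

Step 9
Reactants: 14 western seco acid silyl ether
Product: 15 western hydroxy acid
Conditions: HF·pyridine, pyridine, THF, 0 → 23 °C
Reagents that add atoms: none
Why: Buffered fluoride cleavage of the primary triisopropylsilyl ether leaves the tert-butyl ester, the exocyclic alkene and the carboxylic acid alone.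

Step 10
Reactants: 15 western hydroxy acid
Product: 16 western seven-membered lactone (tert-butyl cis-fused 6-isopropyl-9-methylidene-1-oxo-octahydro-2-benzoxepine-4-carboxylate)
Conditions: 2,4,6-Cl3C6H2COCl, Et3N, THF, 23 °C; then DMAP, toluene (high dilution), 23 °C
Reagents that add atoms: none
Why: Yamaguchi lactonization through the mixed anhydride; the cis ring fusion and the ring-bound cis enoate hold acid and allylic alcohol close, and activating the acyl group instead of the allylic alcohol avoids SN2′ closure to a five-membered lactone.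

Step 11
Reactants: 16 western seven-membered lactone
Product: 17 western spiro-epoxide
Conditions: mCPBA, NaHCO3, CH2Cl2, 0 °C
Reagents that add atoms: 3-chloroperoxybenzoic acid OOC(=O)c1cccc(Cl)c1
Why: Prilezhaev epoxidation selects the electron-rich 1,1-disubstituted alkene over the enoate and should attack the face opposite the axial ring-fusion carbon, so the epoxide oxygen (the future tertiary OH) is trans to the lactone carbonyl and the CH2 cis, as in the target.

Step 12
Reactants: 4 (3E)-5-methyl-1,1-bis(trimethylsilyloxy)hexa-1,3-diene; 18 (5R)-5-(l-menthyloxy)furan-2(5H)-one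
Product: 20 eastern enone lactone acetal [cis-fused (3R)-4-isopropyl-3-(l-menthyloxy)-3a,4-dihydroisobenzofuran-1,7(3H,7aH)-dione], via bis-silyl ketal cycloadduct 19 (not isolated)
Conditions: toluene, BHT (cat.), 80 °C; then 1 M HCl, THF, 0 °C
Reagents that add atoms: none
Why: Concerted but asynchronous normal-demand [4+2] cycloaddition in which the γ-carbon of vinylketene acetal 4 (the CH bearing isopropyl, largest HOMO coefficient) bonds first to the β-carbon of butenolide 18 and the dioxygenated terminus then closes onto the carbonyl α-carbon. The closest known reaction type is the thermal Diels–Alder addition of 5-(menthyloxy)-2(5H)-furanone to 1-silyloxy and 1,1-dioxygenated dienes. The cyclohexene ring is closed by an intermolecular suprafacial [4+2] that forms both new ring C–C bonds at once and is cis-fused to the existing lactone. The two ring-fusion CH centers follow from the cis geometry of the dienophile and from addition anti to the menthyloxy group on the acetal carbon, which fixes the absolute configuration, and the isopropyl-bearing center follows from the E diene geometry and the endo transition state, so isopropyl and the acetal-bearing carbon end up cis. The step needs ortho regiochemistry, one π-face and endo selectivity, secured in turn by the two silyloxy groups on one diene terminus, by the menthyloxy group, and by secondary overlap with the lactone carbonyl of the flat butenolide. Cold acid turns the silyl ketal into the ketone at the carbon that becomes C(CH2OH)= of the cyclohexene, and the butenolide carbonyl that activated and oriented the dienophile is expelled as CO2 in step 19.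

Step 13
Reactants: 20 eastern enone lactone acetal
Product: 21 eastern keto lactone acetal
Conditions: H2 (1 atm), 10% Pd/C, EtOAc, 23 °C
Reagents that add atoms: none
Why: Heterogeneous hydrogenation of the conjugated C=C, as in step 5.

Step 14
Reactants: 21 eastern keto lactone acetal
Product: 22 eastern methylidene lactone acetal
Conditions: Zn, CH2Br2, TiCl4, THF; then 21 in CH2Cl2, 0 → 23 °C
Reagents that add atoms: dibromomethane BrCBr
Why: Lombardo–Takai methylenation of an enolizable ketone beside a lactone, as in step 6.

Step 15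
Reactants: 22 eastern methylidene lactone acetal
Product: 23 eastern diol
Conditions: OsO4 (2 mol %), NMO, acetone/H2O, 0 → 23 °C
Reagents that add atoms: 4-methylmorpholine N-oxide C[N+]1([O-])CCOCC1; water O
Why: Upjohn dihydroxylation should add to the exocyclic alkene from the face away from the all-cis substituents, placing the tertiary OH anti to the lactone carbonyl (the arrangement wanted for step 19; this center is destroyed later).

Step 16
Reactants: 23 eastern diol
Product: 24 eastern primary tert-butyldiphenylsilyl ether
Conditions: tBuPh2SiCl, imidazole, CH2Cl2, 0 °C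
Reagents that add atoms: tert-butyl(chloro)diphenylsilane CC(C)(C)[Si](Cl)(c1ccccc1)c1ccccc1
Why: Selective silylation of the primary hydroxyl (the tertiary one does not react) with a group that survives the acid of step 17 and prevents migration of the lactone onto the primary oxygen.

Step 17
Reactants: 24 eastern primary tert-butyldiphenylsilyl ether
Product: 25 eastern pseudo-acid (hydroxy lactone, both lactol epimers)
Conditions: AcOH/H2O/THF (3:1:1), 55 °C
Reagents that add atoms: water O
Why: Pseudo-ester hydrolysis as in step 7, returning l-menthol; the diphenyl-tert-butylsilyl ether and the tertiary alcohol tolerate aqueous acetic acid.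

Step 18
Reactants: 25 eastern pseudo-acid; 7 tert-butyl 3-[(triisopropylsilyl)oxy]-2-(triphenylphosphoranylidene)propanoate
Product: 26 eastern β-hydroxy acid enoate
Conditions: 7 (2.5 equiv), toluene, 70 °C
Reagents that add atoms: none
Why: Wittig olefination of the lactol with the stabilized ylide as in step 8 should give the E-enoate and free the carboxylic acid next to the tertiary carbinol.

Step 19
Reactants: 26 eastern β-hydroxy acid enoate
Product: 27 eastern cyclohexene bis-silyl tert-butyl ester
Conditions: Me2NCH(OCH2CMe3)2, toluene, 80 °C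
Reagents that add atoms: none
Why: Decarboxylative dehydration of a β-hydroxy acid with an amide acetal (Hara–Eschenmoser fragmentation): the tertiary hydroxyl is activated as an alkoxymethyleniminium leaving group and the anti carboxylate leaves as CO2, so the ring C=C can only form between the former carbinol carbon and the former α-carbon, and the neopentyl acetal cannot esterify the acid.

Step 20
Reactants: 27 eastern cyclohexene bis-silyl tert-butyl ester
Product: 29 eastern dihydroxy acid [(2E)-2-(hydroxymethyl)-3-[(1R,6S)-3-(hydroxymethyl)-6-isopropylcyclohex-2-en-1-yl]prop-2-enoic acid], via bis-silyl carboxylic acid 28 (not isolated)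
Conditions: TFA/CH2Cl2 (1:4), 0 → 23 °C; evaporation; then HF·pyridine, pyridine, THF, 0 → 23 °C
Reagents that add atoms: none
Why: Acidolysis of the tert-butyl ester (alkyl–oxygen cleavage, isobutene) followed in the same flask by fluoride cleavage of both silyl ethers; the inductively deactivated ring alkene and the skipped diene should survive both.

Step 21
Reactants: 17 western spiro-epoxide; 29 eastern dihydroxy acid
Product: 30 tert-butyl ester of the target
Conditions: 29 (1.5 equiv), Cs2CO3 (0.3 equiv), DMF, 50 °C
Reagents that add atoms: none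
Why: Carboxylate opening of a terminal spiro-epoxide by SN2 attack at the unsubstituted CH2 makes the primary ester and frees the tertiary alcohol with retention at the quaternary carbon; the excess acid protonates the alkoxide, and the primary alcohols of 29 do not compete with the carboxylate.

Step 22
Reactants: 30 tert-butyl ester of the target
Product: 31 target acid
Conditions: 85% aq. H3PO4, toluene, 23 °C
Reagents that add atoms: none
Why: Mild acidolysis of the tert-butyl ester by alkyl–oxygen cleavage should leave the lactone, the primary ester, the tertiary alcohol, the allylic alcohols and both alkenes intact.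

**Compound list**

1 | 3-methylbutanal (isovaleraldehyde) | CC(C)CC=O | starting material
2 | malonic acid | OC(=O)CC(=O)O | starting material
3 | (E)-5-methylhex-3-enoic acid | CC(C)/C=C/CC(=O)O | intermediate
4 | (3E)-5-methyl-1,1-bis(trimethylsilyloxy)hexa-1,3-diene | CC(C)/C=C/C=C(O[Si](C)(C)C)O[Si](C)(C)C | intermediate
5 | tert-butyl (triphenylphosphoranylidene)acetate | CC(C)(C)OC(=O)C=P(c1ccccc1)(c1ccccc1)c1ccccc1 | starting material
6 | (chloromethoxy)triisopropylsilane | ClCO[Si](C(C)C)(C(C)C)C(C)C | starting material
7 | tert-butyl 3-[(triisopropylsilyl)oxy]-2-(triphenylphosphoranylidene)propanoate | CC(C)(C)OC(=O)C(CO[Si](C(C)C)(C(C)C)C(C)C)=P(c1ccccc1)(c1ccccc1)c1ccccc1 | intermediate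
8 | (5S)-5-(d-menthyloxy)furan-2(5H)-one, menthyl = (1S,2R,5S)-2-isopropyl-5-methylcyclohexyl | O=C1O[C@H](O[C@H]2C[C@@H](C)CC[C@@H]2C(C)C)C=C1 | starting material
9 | western cycloadduct (not isolated): cis-fused (3S)-4-isopropyl-3-(d-menthyloxy)-7,7-bis(trimethylsilyloxy)-3a,4,7,7a-tetrahydroisobenzofuran-1(3H)-one; H-3a, H-4, H-7a all cis, menthyloxy trans to C-4 | CC(C)[C@H]1C=CC(O[Si](C)(C)C)(O[Si](C)(C)C)[C@H]2C(=O)O[C@H](O[C@H]3C[C@@H](C)CC[C@@H]3C(C)C)[C@@H]12 | intermediate
10 | western enone: cis-fused (3S)-4-isopropyl-3-(d-menthyloxy)-3a,4-dihydroisobenzofuran-1,7(3H,7aH)-dione; H-3a, H-4, H-7a all cis, menthyloxy trans to C-4 | CC(C)[C@H]1C=CC(=O)[C@H]2C(=O)O[C@H](O[C@H]3C[C@@H](C)CC[C@@H]3C(C)C)[C@@H]12 | intermediate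
11 | western keto lactone: 5,6-dihydro derivative of 10 (hexahydroisobenzofuran-1,7-dione), same configuration | CC(C)[C@H]1CCC(=O)[C@H]2C(=O)O[C@H](O[C@H]3C[C@@H](C)CC[C@@H]3C(C)C)[C@@H]12 | intermediate
12 | western methylidene lactone: cis-fused (3S)-4-isopropyl-3-(d-menthyloxy)-7-methylidenehexahydroisobenzofuran-1(3H)-one, H-3a, H-4, H-7a all cis | CC(C)[C@H]1CCC(=C)[C@H]2C(=O)O[C@H](O[C@H]3C[C@@H](C)CC[C@@H]3C(C)C)[C@@H]12 | intermediate
13 | western pseudo-acid: cis-fused 3-hydroxy-4-isopropyl-7-methylidenehexahydroisobenzofuran-1(3H)-one (lactol epimers), H-3a, H-4, H-7a all cis | CC(C)[C@H]1CCC(=C)[C@H]2C(=O)OC(O)[C@@H]12 | intermediate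
14 | western seco acid: all-cis 2-[(1E)-3-tert-butoxy-3-oxo-2-{[(triisopropylsilyl)oxy]methyl}prop-1-enyl]-3-isopropyl-6-methylidenecyclohexane-1-carboxylic acid | CC(C)[C@H]1CCC(=C)[C@@H](C(=O)O)[C@H]1/C=C(\CO[Si](C(C)C)(C(C)C)C(C)C)C(=O)OC(C)(C)C | intermediate
15 | western hydroxy acid: all-cis 2-[(1E)-3-tert-butoxy-2-(hydroxymethyl)-3-oxoprop-1-enyl]-3-isopropyl-6-methylidenecyclohexane-1-carboxylic acid | CC(C)[C@H]1CCC(=C)[C@@H](C(=O)O)[C@H]1/C=C(\CO)C(=O)OC(C)(C)C | intermediate
16 | western lactone: tert-butyl cis-fused 6-isopropyl-9-methylidene-1-oxo-1,3,5a,6,7,8,9,9a-octahydro-2-benzoxepine-4-carboxylate, isopropyl cis to both ring-fusion substituents | CC(C)[C@H]1CCC(=C)[C@H]2C(=O)OCC(C(=O)OC(C)(C)C)=C[C@@H]12 | intermediate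
17 | western spiro-epoxide: 9,2′-spiro-oxirane of 16, epoxide oxygen trans to the lactone carbonyl carbon, epoxide CH2 cis to it | CC(C)[C@H]1CC[C@@]3(CO3)[C@H]2C(=O)OCC(C(=O)OC(C)(C)C)=C[C@@H]12 | intermediate
18 | (5R)-5-(l-menthyloxy)furan-2(5H)-one, menthyl = (1R,2S,5R)-2-isopropyl-5-methylcyclohexyl | O=C1O[C@@H](O[C@@H]2C[C@H](C)CC[C@H]2C(C)C)C=C1 | starting material
19 | eastern cycloadduct (not isolated): (3R) mirror-image ring system of 9 carrying l-menthyloxy | CC(C)[C@@H]1C=CC(O[Si](C)(C)C)(O[Si](C)(C)C)[C@@H]2C(=O)O[C@@H](O[C@@H]3C[C@H](C)CC[C@H]3C(C)C)[C@H]12 | intermediate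
20 | eastern enone: cis-fused (3R)-4-isopropyl-3-(l-menthyloxy)-3a,4-dihydroisobenzofuran-1,7(3H,7aH)-dione; H-3a, H-4, H-7a all cis, menthyloxy trans to C-4 | CC(C)[C@@H]1C=CC(=O)[C@@H]2C(=O)O[C@@H](O[C@@H]3C[C@H](C)CC[C@H]3C(C)C)[C@H]12 | intermediate
21 | eastern keto lactone: 5,6-dihydro derivative of 20 | CC(C)[C@@H]1CCC(=O)[C@@H]2C(=O)O[C@@H](O[C@@H]3C[C@H](C)CC[C@H]3C(C)C)[C@H]12 | intermediate
22 | eastern methylidene lactone: 7-methylidene analogue of 21 | CC(C)[C@@H]1CCC(=C)[C@@H]2C(=O)O[C@@H](O[C@@H]3C[C@H](C)CC[C@H]3C(C)C)[C@H]12 | intermediate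
23 | eastern diol: 7-hydroxy-7-(hydroxymethyl) derivative, tertiary OH trans to the lactone carbonyl carbon | CC(C)[C@@H]1CC[C@](O)(CO)[C@@H]2C(=O)O[C@@H](O[C@@H]3C[C@H](C)CC[C@H]3C(C)C)[C@H]12 | intermediate
24 | eastern silyl ether: primary tert-butyldiphenylsilyl ether of 23 | CC(C)[C@@H]1CC[C@](O)(CO[Si](c3ccccc3)(c4ccccc4)C(C)(C)C)[C@@H]2C(=O)O[C@@H](O[C@@H]3C[C@H](C)CC[C@H]3C(C)C)[C@H]12 | intermediate
25 | eastern pseudo-acid: 3-hydroxy lactone (lactol epimers) from 24 | CC(C)[C@@H]1CC[C@](O)(CO[Si](c3ccccc3)(c4ccccc4)C(C)(C)C)[C@@H]2C(=O)OC(O)[C@H]12 | intermediate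
26 | eastern β-hydroxy acid: 2-[(1E)-3-tert-butoxy-3-oxo-2-{[(triisopropylsilyl)oxy]methyl}prop-1-enyl]-6-hydroxy-6-{[(tert-butyldiphenylsilyl)oxy]methyl}-3-isopropylcyclohexane-1-carboxylic acid; CO2H, alkenyl, isopropyl all cis, OH trans to CO2H | CC(C)[C@@H]1CC[C@](O)(CO[Si](c2ccccc2)(c3ccccc3)C(C)(C)C)[C@H](C(=O)O)[C@@H]1/C=C(\CO[Si](C(C)C)(C(C)C)C(C)C)C(=O)OC(C)(C)C | intermediate
27 | tert-butyl (2E)-3-[(1R,6S)-3-{[(tert-butyldiphenylsilyl)oxy]methyl}-6-isopropylcyclohex-2-en-1-yl]-2-{[(triisopropylsilyl)oxy]methyl}prop-2-enoate | CC(C)[C@@H]1CCC(CO[Si](c2ccccc2)(c3ccccc3)C(C)(C)C)=C[C@@H]1/C=C(\CO[Si](C(C)C)(C(C)C)C(C)C)C(=O)OC(C)(C)C | intermediate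
28 | carboxylic acid of 27 (not isolated) | CC(C)[C@@H]1CCC(CO[Si](c2ccccc2)(c3ccccc3)C(C)(C)C)=C[C@@H]1/C=C(\CO[Si](C(C)C)(C(C)C)C(C)C)C(=O)O | intermediate
29 | (2E)-2-(hydroxymethyl)-3-[(1R,6S)-3-(hydroxymethyl)-6-isopropylcyclohex-2-en-1-yl]prop-2-enoic acid | CC(C)[C@@H]1CCC(CO)=C[C@@H]1/C=C(\CO)C(=O)O | intermediate
30 | tert-butyl (5aR,6R,9S,9aS)-9-hydroxy-9-({[(2E)-2-(hydroxymethyl)-3-[(1R,6S)-3-(hydroxymethyl)-6-isopropylcyclohex-2-en-1-yl]prop-2-enoyl]oxy}methyl)-6-isopropyl-1-oxo-1,3,5a,6,7,8,9,9a-octahydro-2-benzoxepine-4-carboxylate | CC(C)[C@H]1CC[C@@](O)(COC(=O)/C(=C/[C@H]2C=C(CO)CC[C@H]2C(C)C)CO)[C@H]2C(=O)OCC(C(=O)OC(C)(C)C)=C[C@@H]12 | intermediate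
31 | (5aR,6R,9S,9aS)-9-hydroxy-9-({[(2E)-2-(hydroxymethyl)-3-[(1R,6S)-3-(hydroxymethyl)-6-isopropylcyclohex-2-en-1-yl]prop-2-enoyl]oxy}methyl)-6-isopropyl-1-oxo-1,3,5a,6,7,8,9,9a-octahydro-2-benzoxepine-4-carboxylic acid | CC(C)[C@H]1CC[C@@](O)(COC(=O)/C(=C/[C@H]2C=C(CO)CC[C@H]2C(C)C)CO)[C@H]2C(=O)OCC(C(=O)O)=C[C@@H]12 | target

**Step count and risks**

Total step count: 22. Longest linear sequence: 13 steps (1, 2, 12–22).

Steps most likely to fail:

Step 12 (step 4 is the same reaction in the mirror-image series and shares this risk). The cycloaddition may be slow because the doubly oxygenated diene terminus disfavors the s-cis conformer. Silyl transfer or a stepwise Mukaiyama–Michael addition may compete, and endo selectivity may erode, which would place isopropyl trans to the ring-fusion carbons. The fallback sets out from 1 and 18. Wittig homologation of 1 with (triphenylphosphoranylidene)acetaldehyde gives (E)-5-methylhex-2-enal F1. Soft enolisation (tBuMe2SiOTf, Et3N) gives (1E,3E)-1-(tert-butyldimethylsilyloxy)-5-methylhexa-1,3-diene F2, which has no inside substituent and belongs to the diene class already used with this dienophile. Cycloaddition with 18 in toluene at 110 °C should give the all-cis allylic silyl ether adduct F3. Bu4NF gives the allylic alcohol F4, and Dess–Martin oxidation returns to 20. The same sequence with 8 returns to 10.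

Step 21. Opening at the neopentyl-type CH2 may be sluggish, the carboxylate may instead attack the allylic lactone CH2, and base may induce lactone migration once the tertiary alkoxide forms. The fallback sets out from 16 and 27. Upjohn dihydroxylation of 16 (OsO4, NMO), with the same facial preference as step 11, gives the western diol F5. Selective acidolysis of 27 with 85% aq. H3PO4 gives acid 28, here isolated with both silyl ethers in place. Yamaguchi esterification of the primary hydroxyl of F5 with 28 gives the bis-silyl ester F6, and HF·pyridine returns to 30.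

Step 14 (step 6 shares this risk). Enolisation of the β-keto lactone may consume the methylenating reagent or lock the ketone as an unreactive titanium enolate. The fallback sets out from 21 and uses that enolisation. NaH and PhNTf2 give the enol triflate F7. Negishi coupling with Me3SiCH2ZnCl and Pd(PPh3)4 gives the conjugated allylsilane F8. Fluoride-induced protodesilylation (Bu4NF, AcOH), with α-protonation of the dienolate and allylic transposition, returns to 22 with the cis ring fusion. The same sequence from 11 returns to 12.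

Further compounds
F1 | step 12 | (E)-5-methylhex-2-enal | CC(C)C/C=C/C=O
F2 | step 12 | (1E,3E)-1-(tert-butyldimethylsilyloxy)-5-methylhexa-1,3-diene | CC(C)/C=C/C=C/O[Si](C)(C)C(C)(C)C
F3 | step 12 | cis-fused (3R)-7-(tert-butyldimethylsilyloxy)-4-isopropyl-3-(l-menthyloxy)-3a,4,7,7a-tetrahydroisobenzofuran-1(3H)-one, H-3a, H-4, H-7, H-7a all cis | CC(C)[C@@H]1C=C[C@H](O[Si](C)(C)C(C)(C)C)[C@@H]2C(=O)O[C@@H](O[C@@H]3C[C@H](C)CC[C@H]3C(C)C)[C@H]12
F4 | step 12 | cis-fused (3R)-7-hydroxy-4-isopropyl-3-(l-menthyloxy)-3a,4,7,7a-tetrahydroisobenzofuran-1(3H)-one, H-3a, H-4, H-7, H-7a all cis | CC(C)[C@@H]1C=C[C@H](O)[C@@H]2C(=O)O[C@@H](O[C@@H]3C[C@H](C)CC[C@H]3C(C)C)[C@H]12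
F5 | step 21 | tert-butyl (5aR,6R,9S,9aS)-9-hydroxy-9-(hydroxymethyl)-6-isopropyl-1-oxo-1,3,5a,6,7,8,9,9a-octahydro-2-benzoxepine-4-carboxylate | CC(C)[C@H]1CC[C@@](O)(CO)[C@H]2C(=O)OCC(C(=O)OC(C)(C)C)=C[C@@H]12
F6 | step 21 | bis-silyl ether of 30 (ring CH2O–SitBuPh2, side-chain CH2O–Si(iPr)3) | CC(C)[C@H]1CC[C@@](O)(COC(=O)/C(=C/[C@H]2C=C(CO[Si](c3ccccc3)(c4ccccc4)C(C)(C)C)CC[C@H]2C(C)C)CO[Si](C(C)C)(C(C)C)C(C)C)[C@H]2C(=O)OCC(C(=O)OC(C)(C)C)=C[C@@H]12
F7 | step 14 | enol triflate of 21: (3R,3aR,4S)-4-isopropyl-3-(l-menthyloxy)-1-oxo-1,3,3a,4,5,6-hexahydroisobenzofuran-7-yl trifluoromethanesulfonate | CC(C)[C@@H]1CCC(OS(=O)(=O)C(F)(F)F)=C2C(=O)O[C@@H](O[C@@H]3C[C@H](C)CC[C@H]3C(C)C)[C@H]12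
F8 | step 14 | (3R,3aR,4S)-4-isopropyl-3-(l-menthyloxy)-7-[(trimethylsilyl)methyl]-3a,4,5,6-tetrahydroisobenzofuran-1(3H)-one | CC(C)[C@@H]1CCC(C[Si](C)(C)C)=C2C(=O)O[C@@H](O[C@@H]3C[C@H](C)CC[C@H]3C(C)C)[C@H]12
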